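**Retrosynthetic overview**
1. Target 11 ⇐ lactonisation of the threo hydroxy ester 10 ⇐ transfer hydrogenation with dynamic kinetic resolution of the racemic α‑acetoxy ketone 9 (sets C3 and C4 together).
2. 9 ⇐ O‑methylation of hydroquinone 8 ⇐ Mukaiyama–Michael addition of the enol silane of acetoxyacetone to quinone ester 4 (C4a–C4 bond), then rearomatisation.
3. 4 ⇐ Teuber oxidative dearomatisation of phenol 3 (installs the C8 oxygen and makes the future C4a an acceptor carbon).
4. 3 ⇐ methyl 3,4‑dihydroxybenzoate + geranyl bromide.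
5. Ring order: the benzene ring comes from the feedstock (dearomatised, then rearomatised); the lactone ring is closed last.

Assumptions: geranyl = (2E)‑3,7‑dimethylocta‑2,6‑dien‑1‑yl; the target is numbered C1 (C=O), O2, C3 (Me), C4 (OAc), C5 (OMe), C6 (O‑geranyl), C8 (OH) and is the cis‑(3S,4S) lactone; in step 5 the (S,S)‑TsDPEN catalyst is taken to give the (S)‑carbinol as with aryl methyl ketones (the (R,R)‑ligand is used if the sense proves reversed).

**Step 1**
Reactants: 1 methyl 3,4‑dihydroxybenzoate; 2 geranyl bromide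
Product: 3 methyl 4‑(geranyloxy)‑3‑hydroxybenzoate
Conditions: K2CO3 (1.05 equiv), DMF, 0 °C → rt
Reagents that add atoms: none
Why: Williamson etherification; with one equivalent of base the more acidic 4‑OH (para to the ester) is ionised and alkylated selectively, and no stereocentre is formed.

**Step 2**
Reactants: 3 methyl 4‑(geranyloxy)‑3‑hydroxybenzoate
Product: 4 methyl 4‑(geranyloxy)‑3,6‑dioxocyclohexa‑1,4‑diene‑1‑carboxylate
Conditions: (KSO3)2NO (2.5 equiv), KH2PO4 buffer (pH 6), acetone/H2O, Aliquat 336 (cat.), 0 °C → rt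
Reagents that add atoms: Fremy's salt (potassium nitrosodisulfonate), [O]N(S(=O)(=O)[O-])S(=O)(=O)[O-].[K+].[K+]
Why: Teuber oxidation; the nitrosodisulfonate radical oxidises the phenol and traps the phenoxyl radical at the free para position, giving the p‑quinone, so the ring is dearomatised, the C8 oxygen is installed and the CH next to the ester becomes a doubly activated Michael position (no stereocentre).

**Step 3**
Reactants: 4 methyl 4‑(geranyloxy)‑3,6‑dioxocyclohexa‑1,4‑diene‑1‑carboxylate; 5 acetoxyacetone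
Product: 8 methyl 2‑(1‑acetoxy‑2‑oxopropyl)‑4‑(geranyloxy)‑3,6‑dihydroxybenzoate (racemic), via enol silane 6 (not isolated), via O‑silyl hydroquinone 7 (not isolated)
Conditions: 5, TMSOTf, Et3N, CH2Cl2, 0 °C; then 4, −78 → −20 °C; 10% aq. citric acid, THF
Reagents that add atoms: none
Why: Mukaiyama–Michael addition; soft enolisation of 5 on the more acidic acetoxy‑bearing side gives 6, which adds to the ring CH that is β to both the ester and a quinone carbonyl (the other CH is the deactivated β‑carbon of the vinylogous ester), and tautomerisation restores the arene; the new benzylic centre (future C4) is left racemic on purpose because step 5 resolves it dynamically.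

**Step 4**
Reactants: 8 methyl 2‑(1‑acetoxy‑2‑oxopropyl)‑4‑(geranyloxy)‑3,6‑dihydroxybenzoate
Product: 9 methyl 2‑(1‑acetoxy‑2‑oxopropyl)‑4‑(geranyloxy)‑6‑hydroxy‑3‑methoxybenzoate (racemic)
Conditions: MeI (1.3 equiv), K2CO3 (1.2 equiv), acetone, rt, Ar
Reagents that add atoms: iodomethane, CI
Why: Williamson O‑methylation; the 6‑OH is held in the salicylate hydrogen bond, so the free 3‑phenoxide is methylated (as in the mono‑methylation of gentisate esters), and the racemic centre is of no consequence here.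

**Step 5**
Reactants: 9 methyl 2‑(1‑acetoxy‑2‑oxopropyl)‑4‑(geranyloxy)‑6‑hydroxy‑3‑methoxybenzoate
Product: 11 (3S,4S)‑4‑acetoxy‑6‑(geranyloxy)‑8‑hydroxy‑5‑methoxy‑3‑methylisochroman‑1‑one, via hydroxy ester 10 (not isolated)
Conditions: RuCl[(S,S)‑TsDPEN](p‑cymene) (2 mol%), HCO2H/Et3N (5:2), DMF, 30 °C; then PPTS (cat.), PhMe, 50 °C
Reagents that add atoms: none
Why: Proposed new method: Noyori–Ikariya asymmetric transfer hydrogenation with dynamic kinetic resolution, applied to an acyclic α‑acetoxy‑α‑aryl methyl ketone; the C–H flanked by ketone, acetoxy group and arene epimerises through the enol under Et3N, the catalyst delivers hydride to the Re face of the ketone (3S), and this is the Felkin–Anh face (acetoxy anti to hydride) only for the (4S)‑ketone, so the racemate funnels to the (3S,4S)‑threo hydroxy ester 10, which closes under mild acid to the six‑membered lactone before the acetyl group can migrate; the closest known chemistry is the DKR transfer hydrogenation of benzoins and α‑substituted β‑keto esters and the reduction–lactonisation of 2‑(2‑oxopropyl)benzoates to 3‑methyl‑3,4‑dihydroisocoumarins.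

**Compound list**
1 | methyl 3,4‑dihydroxybenzoate | COC(=O)c1ccc(O)c(O)c1 | starting material
2 | geranyl bromide, (2E)‑1‑bromo‑3,7‑dimethylocta‑2,6‑diene | BrC/C=C(\C)CCC=C(C)C | starting material
3 | methyl 4‑(geranyloxy)‑3‑hydroxybenzoate | COC(=O)c1ccc(OC/C=C(\C)CCC=C(C)C)c(O)c1 | intermediate
4 | methyl 4‑(geranyloxy)‑3,6‑dioxocyclohexa‑1,4‑diene‑1‑carboxylate | COC(=O)C1=CC(=O)C(OC/C=C(\C)CCC=C(C)C)=CC1=O | intermediate
5 | acetoxyacetone (2‑oxopropyl acetate) | CC(=O)COC(C)=O | starting material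
6 | (Z)‑1‑acetoxy‑2‑(trimethylsilyloxy)prop‑1‑ene | CC(=O)O/C=C(/C)O[Si](C)(C)C | intermediate
7 | methyl 2‑(1‑acetoxy‑2‑oxopropyl)‑4‑(geranyloxy)‑3‑hydroxy‑6‑(trimethylsilyloxy)benzoate (racemic) | COC(=O)c1c(O[Si](C)(C)C)cc(OC/C=C(\C)CCC=C(C)C)c(O)c1C(OC(C)=O)C(C)=O | intermediate
8 | methyl 2‑(1‑acetoxy‑2‑oxopropyl)‑4‑(geranyloxy)‑3,6‑dihydroxybenzoate (racemic) | COC(=O)c1c(O)cc(OC/C=C(\C)CCC=C(C)C)c(O)c1C(OC(C)=O)C(C)=O | intermediate
9 | methyl 2‑(1‑acetoxy‑2‑oxopropyl)‑4‑(geranyloxy)‑6‑hydroxy‑3‑methoxybenzoate (racemic) | COC(=O)c1c(O)cc(OC/C=C(\C)CCC=C(C)C)c(OC)c1C(OC(C)=O)C(C)=O | intermediate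
10 | methyl 2‑[(1S,2S)‑1‑acetoxy‑2‑hydroxypropyl]‑4‑(geranyloxy)‑6‑hydroxy‑3‑methoxybenzoate | COC(=O)c1c(O)cc(OC/C=C(\C)CCC=C(C)C)c(OC)c1[C@H](OC(C)=O)[C@H](C)O | intermediate
11 | (3S,4S)‑4‑acetoxy‑6‑(geranyloxy)‑8‑hydroxy‑5‑methoxy‑3‑methylisochroman‑1‑one | COc1c(OC/C=C(\C)CCC=C(C)C)cc(O)c2c1[C@H](OC(C)=O)[C@H](C)OC2=O | target

**Step count:** 5 steps in total; longest linear sequence 5 steps (1 → 3 → 4 → 8 → 9 → 11).

**Three steps most likely to fail**

Step 5 (sense and level of the dynamic kinetic resolution on an acyclic dialkyl‑type ketone; slow epimerisation; acetyl migration followed by phthalide formation). The fallback sets out from 9 and comes back at 11. Acid‑catalysed enol‑lactonisation (TsOH cat., PhMe, 80 °C) gives the isocoumarin 4‑acetoxy‑6‑(geranyloxy)‑8‑hydroxy‑5‑methoxy‑3‑methyl‑1H‑isochromen‑1‑one F1. Mild methanolysis of the enol acetate (K2CO3 cat., MeOH, 0 °C) gives 6‑(geranyloxy)‑8‑hydroxy‑5‑methoxy‑3‑methylisochromane‑1,4‑dione F2, a cyclic aryl ketone whose C3 enolises freely. Transfer hydrogenation with the (R,R)‑TsDPEN catalyst under DKR (hydride anti to the 3‑methyl group, cis product, as with 2‑substituted tetralones and 3‑substituted chromanones) gives (3S,4S)‑6‑(geranyloxy)‑4,8‑dihydroxy‑5‑methoxy‑3‑methylisochroman‑1‑one F3. Ac2O/pyridine at 0 °C acetylates the secondary alcohol in preference to the chelated 8‑OH and gives 11.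

Step 3 (regiochemistry of the enol silane formed in the flask; the free ortho‑OH of 8 can close onto the ketone and dehydrate to a benzofuran; the quinone is sensitive to amine). The fallback sets out from 4 and comes back at 9. Na2S2O4 reduces 4 to the hydroquinone methyl 4‑(geranyloxy)‑2,5‑dihydroxybenzoate F4. MeI/K2CO3 methylates the non‑chelated 5‑OH to give methyl 4‑(geranyloxy)‑2‑hydroxy‑5‑methoxybenzoate F5. PhI(OAc)2 in MeOH at 0 °C oxidises this p‑methoxyphenol to the quinone monoketal methyl 4‑(geranyloxy)‑3,3‑dimethoxy‑6‑oxocyclohexa‑1,4‑diene‑1‑carboxylate F6. Enol silane 6 (TMSOTf cat., −78 °C) adds to the CH between the ester‑bearing carbon and the ketal carbon, and the adduct loses methanol on acidic work‑up to give 9 directly. The methyl ether is already in place, so no free ortho‑OH ever sits next to the acetoxy ketone.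

Step 2 (Teuber oxidation of a phenol that carries an ester; stability of the alkoxycarbonyl quinone). The fallback sets out from 3 and comes back at 4. Azo coupling with diazotised sulfanilic acid (aq. Na2CO3/THF, 0 °C) para to the phenol gives methyl 4‑(geranyloxy)‑5‑hydroxy‑2‑[(E)‑(4‑sulfophenyl)diazenyl]benzoate F7. Na2S2O4 cleaves the azo group to methyl 2‑amino‑4‑(geranyloxy)‑5‑hydroxybenzoate F8. FeCl3 in cold dilute HCl oxidises this p‑aminophenol to the quinone imine, whose hydrolysis gives 4.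

**Further compounds**
F1 | step 5 | 4‑acetoxy‑6‑(geranyloxy)‑8‑hydroxy‑5‑methoxy‑3‑methyl‑1H‑isochromen‑1‑one | COc1c(OC/C=C(\C)CCC=C(C)C)cc(O)c2c1C(OC(C)=O)=C(C)OC2=O
F2 | step 5 | 6‑(geranyloxy)‑8‑hydroxy‑5‑methoxy‑3‑methylisochromane‑1,4‑dione (racemic) | COc1c(OC/C=C(\C)CCC=C(C)C)cc(O)c2c1C(=O)C(C)OC2=O
F3 | step 5 | (3S,4S)‑6‑(geranyloxy)‑4,8‑dihydroxy‑5‑methoxy‑3‑methylisochroman‑1‑one | COc1c(OC/C=C(\C)CCC=C(C)C)cc(O)c2c1[C@H](O)[C@H](C)OC2=O
F4 | step 3 | methyl 4‑(geranyloxy)‑2,5‑dihydroxybenzoate | COC(=O)c1cc(O)c(OC/C=C(\C)CCC=C(C)C)cc1O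
F5 | step 3 | methyl 4‑(geranyloxy)‑2‑hydroxy‑5‑methoxybenzoate | COC(=O)c1cc(OC)c(OC/C=C(\C)CCC=C(C)C)cc1O
F6 | step 3 | methyl 4‑(geranyloxy)‑3,3‑dimethoxy‑6‑oxocyclohexa‑1,4‑diene‑1‑carboxylate | COC(=O)C1=CC(OC)(OC)C(OC/C=C(\C)CCC=C(C)C)=CC1=O
F7 | step 2 | methyl 4‑(geranyloxy)‑5‑hydroxy‑2‑[(E)‑(4‑sulfophenyl)diazenyl]benzoate | COC(=O)c1cc(O)c(OC/C=C(\C)CCC=C(C)C)cc1/N=N/c1ccc(cc1)S(=O)(=O)O
F8 | step 2 | methyl 2‑amino‑4‑(geranyloxy)‑5‑hydroxybenzoate | COC(=O)c1cc(O)c(OC/C=C(\C)CCC=C(C)C)cc1N
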